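The tetrahydrofuran ring (O1, C2–C5) is cut at O1–C2 and C4–C5. This exposes the feature the route exploits: C2 bears an electron-rich aryl group cis to the C3 methyl and cis to the C5 aryl, so O1/C5 can come from an aryl aldehyde and C2–C3–C4 from an enantiopure trans-2-aryl-3-methylcyclopropane-1,1-diester. One AlCl3-catalysed (3+2) annulation opens the cyclopropane at C2 with inversion and closes the ring, setting the C2 and C5 stereocentres. The geminal diester at C4 is then trimmed to the C4 methyl, the benzyl ethers are removed, and both erythro aryloxypropanol side chains are built on the bisphenol from ethyl (R)-lactate.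

Key step: step 6

Assumption: ring locants in the text are those of the target core (O1; C2 = aryl carbon cis to the C3 methyl; C3; C4; C5), whereas systematic names of the ester intermediates number the ring from the other end; the (R)-configured prolinol silyl ether is chosen because the (S)-catalyst shields the Re face of the β-carbon of an (E)-3-arylpropenal iminium ion, so the (R)-catalyst leaves that face open to the malonate.

Step 1
Reactants: 1 4-benzyloxy-3-methoxybenzaldehyde (O-benzylvanillin); 2 (triphenylphosphoranylidene)acetaldehyde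
Product: 3 (E)-3-(4-benzyloxy-3-methoxyphenyl)prop-2-enal
Conditions: 2 (1.2 equiv), toluene, 90 °C
Reagents that add atoms: none
Why: Wittig olefination with the stabilised formyl ylide should give the E-enal, and the small excess of ylide keeps a second homologation of the product minor.

Step 2
Reactants: 3 (E)-3-(4-benzyloxy-3-methoxyphenyl)prop-2-enal; 4 dimethyl bromomalonate
Product: 5 dimethyl (2R,3S)-2-(4-benzyloxy-3-methoxyphenyl)-3-formylcyclopropane-1,1-dicarboxylate (formyl trans to aryl)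
Conditions: (R)-2-[diphenyl(trimethylsilyloxy)methyl]pyrrolidine (20 mol %), 2,6-lutidine, CH2Cl2, 0 °C to rt
Reagents that add atoms: none
Why: Organocatalytic Michael-initiated ring closure: the iminium ion formed with the (R)-catalyst exposes the Re face of the β-carbon to the bromomalonate (aryl-bearing centre R), and the enamine then closes by 3-exo-tet displacement of bromide to the trans aldehyde, which is also the thermodynamically preferred isomer at the epimerisable formyl carbon.

Step 3
Reactants: 5 dimethyl (2R,3S)-2-(4-benzyloxy-3-methoxyphenyl)-3-formylcyclopropane-1,1-dicarboxylate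
Product: 6 dimethyl (2R,3S)-2-(4-benzyloxy-3-methoxyphenyl)-3-(hydroxymethyl)cyclopropane-1,1-dicarboxylate
Conditions: NaBH4, MeOH, −20 °C; aq NH4Cl
Reagents that add atoms: none
Why: Borohydride reduction of the aldehyde is far faster than attack on the esters, and the low temperature with a buffered quench should keep the alkoxide from lactonising onto the cis ester; no stereocentre is touched.

Step 4
Reactants: 6 dimethyl (2R,3S)-2-(4-benzyloxy-3-methoxyphenyl)-3-(hydroxymethyl)cyclopropane-1,1-dicarboxylate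
Product: 7 dimethyl (2R,3S)-2-(4-benzyloxy-3-methoxyphenyl)-3-(methanesulfonyloxymethyl)cyclopropane-1,1-dicarboxylate
Conditions: MsCl, Et3N, CH2Cl2, −10 °C; used crude
Reagents that add atoms: methanesulfonyl chloride, CS(=O)(=O)Cl
Why: Mesylation of a primary alcohol through sulfene is fast at low temperature, and the two ring esters make this cyclopropylcarbinyl mesylate a poor ioniser, so it should survive when used without chromatography.

Step 5
Reactants: 7 dimethyl (2R,3S)-2-(4-benzyloxy-3-methoxyphenyl)-3-(methanesulfonyloxymethyl)cyclopropane-1,1-dicarboxylate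
Product: 8 dimethyl (2R,3S)-2-(4-benzyloxy-3-methoxyphenyl)-3-methylcyclopropane-1,1-dicarboxylate (aryl trans to methyl)
Conditions: NaBH4, DMSO, 25–40 °C
Reagents that add atoms: none
Why: SN2 displacement of the primary mesylate by borohydride in a dipolar aprotic solvent turns CH2OMs into CH3 without cationic or radical intermediates that would open the ring, and leaves the esters, the benzyl ether and both stereocentres untouched.

Step 6
Reactants: 8 dimethyl (2R,3S)-2-(4-benzyloxy-3-methoxyphenyl)-3-methylcyclopropane-1,1-dicarboxylate; 1 4-benzyloxy-3-methoxybenzaldehyde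
Product: 9 dimethyl (2S,4R,5S)-2,5-bis(4-benzyloxy-3-methoxyphenyl)-4-methyltetrahydrofuran-3,3-dicarboxylate (2,5-cis diaryl; 4-methyl cis to 5-aryl)
Conditions: AlCl3 (15 mol %), aldehyde 1 in slight excess, CH2Cl2, 0 °C to rt; Et3N quench at full conversion
Reagents that add atoms: none
Why: AlCl3 chelates the geminal diester and polarises the bond between the aryl-bearing carbon and the diester carbon of 8, the carbonyl oxygen of 1 attacks that carbon from the rear in an SN2-like opening (O1–C2, inversion), and the malonate enolate of the resulting zwitterion then adds to the oxocarbenium carbon (C4–C5). The closest known reaction type is the Lewis acid-catalysed (3+2) annulation of 2-arylcyclopropane-1,1-diesters with aldehydes to 2,5-cis tetrahydrofurans, which is established with AlCl3 for electron-rich trans-2-aryl-3-substituted cyclopropanes. The tetrahydrofuran ring closes in a formally 5-(enolexo)-endo-trig mode, since the C5=O1 bond of the oxocarbenium ion ends up inside the ring, a closure that is routine for such cationic acceptors (Prins- and Mannich-type cyclisations). C2 is controlled by the R centre of 8 through stereospecific inversion, which turns the trans aryl/methyl pair into the cis C2-aryl/C3-methyl pair while C3 is untouched, and C5 is controlled by an envelope transition state with both aryl groups pseudo-equatorial, which gives the 2,5-cis ring. The step needs inversion to outrun ionisation at the p-alkoxybenzylic carbon; catalytic Lewis acid, low temperature, a modest excess of the nucleophilic p-alkoxy aldehyde and a prompt quench should secure this, and because C3 stays fixed any leakage would give separable diastereomers and not the enantiomer.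

Step 7
Reactants: 9 dimethyl (2S,4R,5S)-2,5-bis(4-benzyloxy-3-methoxyphenyl)-4-methyltetrahydrofuran-3,3-dicarboxylate
Product: 11 methyl (2R,3R,4R,5S)-2,5-bis(4-benzyloxy-3-methoxyphenyl)-4-methyltetrahydrofuran-3-carboxylate (ester trans to both neighbours), via 3-epimeric monoester 10 (not isolated)
Conditions: LiCl, H2O, DMSO, 150 °C; then NaOMe (0.3 equiv), MeOH, 40 °C
Reagents that add atoms: none
Why: Krapcho dealkoxycarbonylation (chloride attack on a methyl group, loss of CO2) leaves an ester enolate whose protonation from the open face is expected to give mainly the all-cis epimer 10, and methoxide then equilibrates this single enolisable centre to the isomer with CO2Me trans to the neighbouring aryl and methyl groups, the thermodynamic minimum, which fixes C4 of the target.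

Step 8
Reactants: 11 methyl (2R,3R,4R,5S)-2,5-bis(4-benzyloxy-3-methoxyphenyl)-4-methyltetrahydrofuran-3-carboxylate
Product: 12 [(2R,3S,4R,5S)-2,5-bis(4-benzyloxy-3-methoxyphenyl)-4-methyltetrahydrofuran-3-yl]methanol
Conditions: LiAlH4, THF, 0 °C
Reagents that add atoms: none
Why: LiAlH4 reduction of the ester to the primary alcohol leaves the benzyl ethers and the ring untouched, and no centre remains enolisable afterwards.

Step 9
Reactants: 12 [(2R,3S,4R,5S)-2,5-bis(4-benzyloxy-3-methoxyphenyl)-4-methyltetrahydrofuran-3-yl]methanol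
Product: 13 [(2R,3S,4R,5S)-2,5-bis(4-benzyloxy-3-methoxyphenyl)-4-methyltetrahydrofuran-3-yl]methyl methanesulfonate
Conditions: MsCl, Et3N, CH2Cl2, 0 °C
Reagents that add atoms: methanesulfonyl chloride, CS(=O)(=O)Cl
Why: Standard mesylation of a primary alcohol (sulfene pathway), here with no cation-stabilising neighbour, so the product should be stable.

Step 10
Reactants: 13 [(2R,3S,4R,5S)-2,5-bis(4-benzyloxy-3-methoxyphenyl)-4-methyltetrahydrofuran-3-yl]methyl methanesulfonate
Product: 14 (2S,3R,4R,5R)-2,5-bis(4-benzyloxy-3-methoxyphenyl)-3,4-dimethyltetrahydrofuran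
Conditions: LiEt3BH, THF, 0 °C to rt
Reagents that add atoms: none
Why: LiEt3BH displaces the primary mesylate by SN2 hydride transfer, a standard deoxygenation that tolerates the β-branch and converts the former ester carbon into the C4 methyl.

Step 11
Reactants: 14 (2S,3R,4R,5R)-2,5-bis(4-benzyloxy-3-methoxyphenyl)-3,4-dimethyltetrahydrofuran
Product: 15 4,4'-[(2S,3R,4R,5R)-3,4-dimethyltetrahydrofuran-2,5-diyl]bis(2-methoxyphenol)
Conditions: H2 (1 atm), 10% Pd/C, EtOAc, rt
Reagents that add atoms: none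
Why: Catalytic hydrogenolysis cleaves aryl benzyl ethers much faster than the ring benzylic C–O bonds under neutral conditions at 1 atm, so stopping after uptake of two equivalents should leave the tetrahydrofuran intact.

Step 12
Reactants: 15 4,4'-[(2S,3R,4R,5R)-3,4-dimethyltetrahydrofuran-2,5-diyl]bis(2-methoxyphenol); 16 ethyl (R)-lactate (2.6 equiv)
Product: 17 diethyl (2S,2'S)-2,2'-{[(2S,3R,4R,5R)-3,4-dimethyltetrahydrofuran-2,5-diyl]bis[(2-methoxy-4,1-phenylene)oxy]}dipropanoate
Conditions: PPh3, DIAD, THF, 0 °C to rt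
Reagents that add atoms: none
Why: Double Mitsunobu etherification: each phenol displaces the activated hydroxyl of 16 by SN2 with clean inversion, so the (R)-lactate gives the S configuration at both aryloxy-bearing side-chain carbons.

Step 13
Reactants: 17 diethyl (2S,2'S)-2,2'-{[(2S,3R,4R,5R)-3,4-dimethyltetrahydrofuran-2,5-diyl]bis[(2-methoxy-4,1-phenylene)oxy]}dipropanoate
Product: 18 (2S,2'S)-2,2'-{[(2S,3R,4R,5R)-3,4-dimethyltetrahydrofuran-2,5-diyl]bis[(2-methoxy-4,1-phenylene)oxy]}bis(N-methoxy-N-methylpropanamide)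
Conditions: MeNHOMe·HCl, iPrMgCl, THF, −20 °C
Reagents that add atoms: N,O-dimethylhydroxylamine hydrochloride, CNOC.Cl
Why: Weinreb amide formation: the chloromagnesium amide of N,O-dimethylhydroxylamine adds to each ester carbonyl at −20 °C faster than it deprotonates the α-aryloxy carbon, so both S centres should be kept.

Step 14
Reactants: 18 (2S,2'S)-2,2'-{[(2S,3R,4R,5R)-3,4-dimethyltetrahydrofuran-2,5-diyl]bis[(2-methoxy-4,1-phenylene)oxy]}bis(N-methoxy-N-methylpropanamide); 19 4-bromoveratrole (3 equiv)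
Product: 21 (2S,2'S)-2,2'-{[(2S,3R,4R,5R)-3,4-dimethyltetrahydrofuran-2,5-diyl]bis[(2-methoxy-4,1-phenylene)oxy]}bis[1-(3,4-dimethoxyphenyl)propan-1-one], via 3,4-dimethoxyphenylmagnesium bromide 20 (not isolated)
Conditions: 19 (3 equiv), Mg (3.3 equiv), THF, rt to 40 °C; then 18, THF, −10 to 0 °C; cold aq NH4Cl
Reagents that add atoms: none
Why: Weinreb ketone synthesis: two equivalents of the aryl Grignard reagent 20 are consumed, one per amide, and the magnesium chelate of each tetrahedral adduct survives until the cold acidic quench, which prevents over-addition and keeps the α-aryloxy ketone from meeting base.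

Step 15
Reactants: 21 (2S,2'S)-2,2'-{[(2S,3R,4R,5R)-3,4-dimethyltetrahydrofuran-2,5-diyl]bis[(2-methoxy-4,1-phenylene)oxy]}bis[1-(3,4-dimethoxyphenyl)propan-1-one]
Product: 22 (1R,1'R,2S,2'S)-2,2'-{[(2S,3R,4R,5R)-3,4-dimethyltetrahydrofuran-2,5-diyl]bis[(2-methoxy-4,1-phenylene)oxy]}bis[1-(3,4-dimethoxyphenyl)propan-1-ol] (CNP0116650.13)
Conditions: Zn(BH4)2 (from ZnCl2 and NaBH4), Et2O–THF, −30 to 0 °C
Reagents that add atoms: none
Why: Chelation-controlled reduction (Cram-chelate model): divalent zinc bridges the ketone and α-aryloxy oxygens and hydride is delivered from the face carrying the α-hydrogen, which sets both new carbinol centres as R, anti (erythro) to the S aryloxy centres.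

Compound list

1 | 4-benzyloxy-3-methoxybenzaldehyde (O-benzylvanillin) | COc1cc(C=O)ccc1OCc1ccccc1 | starting material
2 | (triphenylphosphoranylidene)acetaldehyde | O=CC=P(c1ccccc1)(c1ccccc1)c1ccccc1 | starting material
3 | (E)-3-(4-benzyloxy-3-methoxyphenyl)prop-2-enal | COc1cc(/C=C/C=O)ccc1OCc1ccccc1 | intermediate
4 | dimethyl bromomalonate | COC(=O)C(Br)C(=O)OC | starting material
5 | dimethyl (2R,3S)-2-(4-benzyloxy-3-methoxyphenyl)-3-formylcyclopropane-1,1-dicarboxylate | COC(=O)C1(C(=O)OC)[C@@H](C=O)[C@@H]1c1ccc(OCc2ccccc2)c(OC)c1 | intermediate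
6 | dimethyl (2R,3S)-2-(4-benzyloxy-3-methoxyphenyl)-3-(hydroxymethyl)cyclopropane-1,1-dicarboxylate | COC(=O)C1(C(=O)OC)[C@@H](CO)[C@@H]1c1ccc(OCc2ccccc2)c(OC)c1 | intermediate
7 | dimethyl (2R,3S)-2-(4-benzyloxy-3-methoxyphenyl)-3-(methanesulfonyloxymethyl)cyclopropane-1,1-dicarboxylate | COC(=O)C1(C(=O)OC)[C@@H](COS(C)(=O)=O)[C@@H]1c1ccc(OCc2ccccc2)c(OC)c1 | intermediate
8 | dimethyl (2R,3S)-2-(4-benzyloxy-3-methoxyphenyl)-3-methylcyclopropane-1,1-dicarboxylate | COC(=O)C1(C(=O)OC)[C@@H](C)[C@@H]1c1ccc(OCc2ccccc2)c(OC)c1 | intermediate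
9 | dimethyl (2S,4R,5S)-2,5-bis(4-benzyloxy-3-methoxyphenyl)-4-methyltetrahydrofuran-3,3-dicarboxylate | O1[C@@H](c2ccc(OCc3ccccc3)c(OC)c2)C(C(=O)OC)(C(=O)OC)[C@@H](C)[C@H]1c1ccc(OCc2ccccc2)c(OC)c1 | intermediate
10 | methyl (2R,3S,4R,5S)-2,5-bis(4-benzyloxy-3-methoxyphenyl)-4-methyltetrahydrofuran-3-carboxylate (all-cis 3-epimer) | COc1cc(ccc1OCc1ccccc1)[C@H]1O[C@@H](c2ccc(OCc3ccccc3)c(OC)c2)[C@@H](C(=O)OC)[C@H]1C | intermediate
11 | methyl (2R,3R,4R,5S)-2,5-bis(4-benzyloxy-3-methoxyphenyl)-4-methyltetrahydrofuran-3-carboxylate | COc1cc(ccc1OCc1ccccc1)[C@H]1O[C@@H](c2ccc(OCc3ccccc3)c(OC)c2)[C@H](C(=O)OC)[C@H]1C | intermediate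
12 | [(2R,3S,4R,5S)-2,5-bis(4-benzyloxy-3-methoxyphenyl)-4-methyltetrahydrofuran-3-yl]methanol | COc1cc(ccc1OCc1ccccc1)[C@H]1O[C@@H](c2ccc(OCc3ccccc3)c(OC)c2)[C@H](CO)[C@H]1C | intermediate
13 | [(2R,3S,4R,5S)-2,5-bis(4-benzyloxy-3-methoxyphenyl)-4-methyltetrahydrofuran-3-yl]methyl methanesulfonate | COc1cc(ccc1OCc1ccccc1)[C@H]1O[C@@H](c2ccc(OCc3ccccc3)c(OC)c2)[C@H](COS(C)(=O)=O)[C@H]1C | intermediate
14 | (2S,3R,4R,5R)-2,5-bis(4-benzyloxy-3-methoxyphenyl)-3,4-dimethyltetrahydrofuran | COc1cc(ccc1OCc1ccccc1)[C@H]1O[C@@H](c2ccc(OCc3ccccc3)c(OC)c2)[C@H](C)[C@H]1C | intermediate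
15 | 4,4'-[(2S,3R,4R,5R)-3,4-dimethyltetrahydrofuran-2,5-diyl]bis(2-methoxyphenol) | COc1cc(ccc1O)[C@H]1O[C@@H](c2ccc(O)c(OC)c2)[C@H](C)[C@H]1C | intermediate
16 | ethyl (R)-lactate | CCOC(=O)[C@@H](C)O | starting material
17 | diethyl (2S,2'S)-2,2'-{[(2S,3R,4R,5R)-3,4-dimethyltetrahydrofuran-2,5-diyl]bis[(2-methoxy-4,1-phenylene)oxy]}dipropanoate | COc1cc(ccc1O[C@@H](C)C(=O)OCC)[C@H]1O[C@@H](c2ccc(O[C@@H](C)C(=O)OCC)c(OC)c2)[C@H](C)[C@H]1C | intermediate
18 | (2S,2'S)-2,2'-{[(2S,3R,4R,5R)-3,4-dimethyltetrahydrofuran-2,5-diyl]bis[(2-methoxy-4,1-phenylene)oxy]}bis(N-methoxy-N-methylpropanamide) | COc1cc(ccc1O[C@@H](C)C(=O)N(C)OC)[C@H]1O[C@@H](c2ccc(O[C@@H](C)C(=O)N(C)OC)c(OC)c2)[C@H](C)[C@H]1C | intermediate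
19 | 4-bromoveratrole (4-bromo-1,2-dimethoxybenzene) | COc1ccc(Br)cc1OC | starting material
20 | 3,4-dimethoxyphenylmagnesium bromide | COc1ccc([Mg]Br)cc1OC | intermediate
21 | (2S,2'S)-2,2'-{[(2S,3R,4R,5R)-3,4-dimethyltetrahydrofuran-2,5-diyl]bis[(2-methoxy-4,1-phenylene)oxy]}bis[1-(3,4-dimethoxyphenyl)propan-1-one] | COc1cc(ccc1O[C@@H](C)C(=O)c1ccc(OC)c(OC)c1)[C@H]1O[C@@H](c2ccc(O[C@@H](C)C(=O)c3ccc(OC)c(OC)c3)c(OC)c2)[C@H](C)[C@H]1C | intermediate
22 | (1R,1'R,2S,2'S)-2,2'-{[(2S,3R,4R,5R)-3,4-dimethyltetrahydrofuran-2,5-diyl]bis[(2-methoxy-4,1-phenylene)oxy]}bis[1-(3,4-dimethoxyphenyl)propan-1-ol] | COc1ccc([C@@H](O)[C@H](C)Oc2ccc([C@H]3O[C@@H](c4ccc(O[C@@H](C)[C@H](O)c5ccc(OC)c(OC)c5)c(OC)c4)[C@H](C)[C@H]3C)cc2OC)cc1OC | target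

Total step count: 15. Longest linear sequence: 15 steps (1 to 22); compounds 2, 4, 16 and 19 are purchased.

Steps most likely to fail

Step 6. Ionisation of the electron-rich cyclopropane, or Lewis-acid reopening of the product at a benzylic C–O bond, may compete with the SN2-like opening and erode the 2,3-cis and 2,5-cis relationships. The fallback sets out from 1 and comes back at 14; it places the C2 aryl group cis to the C3 methyl by hydride delivery instead of by inversion. Brown-type (E)-crotylboration of 1 with (E)-crotyl-B(Ipc)2 made from (+)-Ipc2BOMe (−78 °C, then NaOH/H2O2) would give the anti alcohol (1R,2R)-1-(4-benzyloxy-3-methoxyphenyl)-2-methylbut-3-en-1-ol F1. Hydroboration–oxidation (9-BBN, then NaOH/H2O2) would give (3R,4R)-4-(4-benzyloxy-3-methoxyphenyl)-3-methylbutane-1,4-diol F2, and oxidative lactonisation (TEMPO, PhI(OAc)2) would give the trans lactone (4R,5R)-5-(4-benzyloxy-3-methoxyphenyl)-4-methyldihydrofuran-2(3H)-one F3. Enolate methylation (LDA, MeI, −78 °C) anti to the neighbouring methyl would give the all-trans lactone (3R,4R,5R)-5-(4-benzyloxy-3-methoxyphenyl)-3,4-dimethyldihydrofuran-2(3H)-one F4. Addition of 4-benzyloxy-3-methoxyphenyllithium F5, made from purchased 1-benzyloxy-4-bromo-2-methoxybenzene and n-BuLi at −78 °C, would give the hemiketal (3R,4R,5R)-2,5-bis(4-benzyloxy-3-methoxyphenyl)-3,4-dimethyltetrahydrofuran-2-ol F6. Et3SiH with BF3·OEt2 at −78 °C would then reduce the derived aryl oxocarbenium ion from the face opposite the adjacent methyl, placing the new aryl group cis to it and giving 14.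

Step 5. The cyclopropylcarbinyl mesylate may ionise with homoallyl ring opening towards the p-alkoxybenzylic position, or lactonise onto the cis ester, before hydride displacement occurs. The fallback sets out from 6 and comes back at 14; it carries the oxygenated carbon through the annulation and removes both oxygens once the ring exists, when no cyclopropylcarbinyl leaving group is involved. Silylation of 6 (TBDPSCl, imidazole) would give dimethyl (2R,3S)-2-(4-benzyloxy-3-methoxyphenyl)-3-[(tert-butyldiphenylsilyloxy)methyl]cyclopropane-1,1-dicarboxylate F7. The AlCl3-catalysed annulation with 1 would give the analogue of 9 with CH2OTBDPS in place of the ring methyl, dimethyl 2,5-cis-2,5-bis(4-benzyloxy-3-methoxyphenyl)-4-[(tert-butyldiphenylsilyloxy)methyl]tetrahydrofuran-3,3-dicarboxylate F8. LiCl in wet DMSO followed by NaOMe would give the monoester analogue of 11, methyl 2,5-bis(4-benzyloxy-3-methoxyphenyl)-4-[(tert-butyldiphenylsilyloxy)methyl]tetrahydrofuran-3-carboxylate F9. LiAlH4 would give the silyl-protected alcohol {2,5-bis(4-benzyloxy-3-methoxyphenyl)-4-[(tert-butyldiphenylsilyloxy)methyl]tetrahydrofuran-3-yl}methanol F10, and TBAF would give the trans diol [2,5-bis(4-benzyloxy-3-methoxyphenyl)tetrahydrofuran-3,4-diyl]dimethanol F11. MsCl with Et3N would give the bis-mesylate [2,5-bis(4-benzyloxy-3-methoxyphenyl)tetrahydrofuran-3,4-diyl]bis(methylene) dimethanesulfonate F12, and LiEt3BH would reduce both mesylates to give 14.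

Step 14. The basic arylmagnesium reagent may enolise the α-aryloxy amide or ketone (epimerisation at the aryloxy carbon), and the second amide may not convert fully. The fallback sets out from 15 and 16 and comes back at 21; it assembles the aryl ketone before it is attached and forms the C–O bonds by SN2 etherification. Compound 16 would be converted (MeNHOMe·HCl, iPrMgCl, −20 °C) into (R)-2-hydroxy-N-methoxy-N-methylpropanamide F13, and excess Grignard reagent 20 would give (R)-1-(3,4-dimethoxyphenyl)-2-hydroxypropan-1-one F14. TsCl in pyridine would give (R)-1-(3,4-dimethoxyphenyl)-1-oxopropan-2-yl 4-methylbenzenesulfonate F15. Double alkylation of 15 with F15 under the phosphazene base BEMP (CH2Cl2, rt) would proceed with inversion at both carbons to give 21.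

Further compounds

F1 | step 6 | (1R,2R)-1-(4-benzyloxy-3-methoxyphenyl)-2-methylbut-3-en-1-ol | O[C@@H](c1ccc(OCc2ccccc2)c(OC)c1)[C@H](C)C=C
F2 | step 6 | (3R,4R)-4-(4-benzyloxy-3-methoxyphenyl)-3-methylbutane-1,4-diol | O[C@@H](c1ccc(OCc2ccccc2)c(OC)c1)[C@H](C)CCO
F3 | step 6 | (4R,5R)-5-(4-benzyloxy-3-methoxyphenyl)-4-methyldihydrofuran-2(3H)-one | O=C1O[C@@H](c2ccc(OCc3ccccc3)c(OC)c2)[C@H](C)C1
F4 | step 6 | (3R,4R,5R)-5-(4-benzyloxy-3-methoxyphenyl)-3,4-dimethyldihydrofuran-2(3H)-one | O=C1O[C@@H](c2ccc(OCc3ccccc3)c(OC)c2)[C@H](C)[C@H]1C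
F5 | step 6 | 4-benzyloxy-3-methoxyphenyllithium | [Li]c1ccc(OCc2ccccc2)c(OC)c1
F6 | step 6 | (3R,4R,5R)-2,5-bis(4-benzyloxy-3-methoxyphenyl)-3,4-dimethyltetrahydrofuran-2-ol (anomer mixture) | OC1(c2ccc(OCc3ccccc3)c(OC)c2)O[C@@H](c2ccc(OCc3ccccc3)c(OC)c2)[C@H](C)[C@H]1C
F7 | step 5 | dimethyl (2R,3S)-2-(4-benzyloxy-3-methoxyphenyl)-3-[(tert-butyldiphenylsilyloxy)methyl]cyclopropane-1,1-dicarboxylate | COC(=O)C1(C(=O)OC)[C@@H](CO[Si](c2ccccc2)(c2ccccc2)C(C)(C)C)[C@@H]1c1ccc(OCc2ccccc2)c(OC)c1
F8 | step 5 | dimethyl 2,5-cis-2,5-bis(4-benzyloxy-3-methoxyphenyl)-4-[(tert-butyldiphenylsilyloxy)methyl]tetrahydrofuran-3,3-dicarboxylate (configured as 9) | O1[C@@H](c2ccc(OCc3ccccc3)c(OC)c2)C(C(=O)OC)(C(=O)OC)[C@@H](CO[Si](c2ccccc2)(c2ccccc2)C(C)(C)C)[C@H]1c1ccc(OCc2ccccc2)c(OC)c1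
F9 | step 5 | methyl 2,5-bis(4-benzyloxy-3-methoxyphenyl)-4-[(tert-butyldiphenylsilyloxy)methyl]tetrahydrofuran-3-carboxylate (configured as 11) | COc1cc(ccc1OCc1ccccc1)[C@H]1O[C@@H](c2ccc(OCc3ccccc3)c(OC)c2)[C@H](C(=O)OC)[C@H]1CO[Si](c1ccccc1)(c1ccccc1)C(C)(C)C
F10 | step 5 | {2,5-bis(4-benzyloxy-3-methoxyphenyl)-4-[(tert-butyldiphenylsilyloxy)methyl]tetrahydrofuran-3-yl}methanol (configured as 12) | COc1cc(ccc1OCc1ccccc1)[C@H]1O[C@@H](c2ccc(OCc3ccccc3)c(OC)c2)[C@H](CO)[C@H]1CO[Si](c1ccccc1)(c1ccccc1)C(C)(C)C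
F11 | step 5 | [2,5-bis(4-benzyloxy-3-methoxyphenyl)tetrahydrofuran-3,4-diyl]dimethanol (3,4-trans; configured as 12) | COc1cc(ccc1OCc1ccccc1)[C@H]1O[C@@H](c2ccc(OCc3ccccc3)c(OC)c2)[C@H](CO)[C@H]1CO
F12 | step 5 | [2,5-bis(4-benzyloxy-3-methoxyphenyl)tetrahydrofuran-3,4-diyl]bis(methylene) dimethanesulfonate (configured as 13) | COc1cc(ccc1OCc1ccccc1)[C@H]1O[C@@H](c2ccc(OCc3ccccc3)c(OC)c2)[C@H](COS(C)(=O)=O)[C@H]1COS(C)(=O)=O
F13 | step 14 | (R)-2-hydroxy-N-methoxy-N-methylpropanamide | C[C@@H](O)C(=O)N(C)OC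
F14 | step 14 | (R)-1-(3,4-dimethoxyphenyl)-2-hydroxypropan-1-one | C[C@@H](O)C(=O)c1ccc(OC)c(OC)c1
F15 | step 14 | (R)-1-(3,4-dimethoxyphenyl)-1-oxopropan-2-yl 4-methylbenzenesulfonate | C[C@@H](OS(=O)(=O)c1ccc(C)cc1)C(=O)c1ccc(OC)c(OC)c1
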